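The route rests on cutting the C14–C15 bond inside the unbranched C9–C23 polymethylene tether that links the C5–C8 diyne to C2 of the furan ring. Both carbons are primary, unactivated and remote from every functional group, so each half derives from an ω-bromide: the C15 bromide is reversed in polarity as a Grignard reagent and joined to the C14 bromide by copper-catalysed sp3–sp3 coupling. The C1 acid travels unprotected as its chloromagnesium salt, so this one operation gives the target directly. Its precursors are 2-(9-bromononyl)furan and 14-bromotetradeca-5,7-diynoic acid, the latter built by Cadiot–Chodkiewicz coupling.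

Key step: step 4

Assumption: the target has no stereocentre and no stereogenic double bond, so it is one achiral compound and no stereocontrol is needed; 8-bromooct-1-yne is taken as a commercial starting material.

Step 1
Reactants: 1 furan; 2 1,9-dibromononane
Product: 4 2-(9-bromononyl)furan, via 2-furyllithium 3 (not isolated)
Conditions: n-BuLi, THF, −78 → 0 °C; then 2 (3 equiv), THF, −78 °C → rt
Reagents that add atoms: none
Why: Furan is deprotonated at C2 (α-lithiation next to the ring oxygen) and the 2-furyllithium is alkylated by SN2 displacement of one primary bromide, the three-fold excess of the symmetrical dibromide limiting double substitution.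

Step 2
Reactants: 5 8-bromooct-1-yne
Product: 6 1,8-dibromooct-1-yne
Conditions: NBS, AgNO3 (cat.), acetone, rt, dark
Reagents that add atoms: N-bromosuccinimide, O=C1CCC(=O)N1Br
Why: Silver-catalysed electrophilic bromination of the terminal alkyne C–H should give the 1-bromoalkyne while the primary alkyl bromide stays untouched.

Step 3
Reactants: 6 1,8-dibromooct-1-yne; 7 hex-5-ynoic acid
Product: 8 14-bromotetradeca-5,7-diynoic acid
Conditions: CuCl (5 mol%), NH2OH·HCl, n-BuNH2, H2O/MeOH/THF, 0 °C; then 1 M HCl
Reagents that add atoms: none
Why: Cadiot–Chodkiewicz coupling, in which the copper(I) acetylide of 7 (a free alkynoic acid, carried as its ammonium salt) should react with the C(sp)–Br bond of 6 much faster than the amine displaces the primary C(sp3)–Br at 0 °C.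

Step 4
Reactants: 4 2-(9-bromononyl)furan; 8 14-bromotetradeca-5,7-diynoic acid
Product: 11 23-(furan-2-yl)tricosa-5,7-diynoic acid, via 9-(furan-2-yl)nonylmagnesium bromide 9 (not isolated), via chloromagnesium 14-bromotetradeca-5,7-diynoate 10 (not isolated)
Conditions: 4, Mg, THF, 40 °C; 8, MeMgCl (1.0 equiv), THF, −20 °C; then Li2CuCl4 (3 mol%), slow addition of 9 (about 1.4 equiv), THF, −20 → 0 °C; cold aq. HCl to pH 3
Reagents that add atoms: none
Why: Kochi-type copper-catalysed Grignard–alkyl halide coupling (Li2CuCl4), in the known variant that uses chloromagnesium salts of ω-bromo acids: 9 transmetalates to an alkylcuprate, which displaces the primary C14 bromide of 10 by SN2-type oxidative addition, and reductive elimination from the dialkylcopper(III) species forms the C14–C15 bond and returns Cu(I). The step reverses the polarity of C15, which began as an alkyl bromide like C14, so two ω-bromides are united. No ring is closed and no stereocentre is formed. The selectivity needed is chemoselectivity for C(sp3)–Br substitution: the C1 carboxyl group is shielded as its anionic magnesium carboxylate, which Grignard reagents do not attack at −20 °C; the internal, dialkyl-substituted C5–C8 diyne should not be carbometalated under catalytic copper below 0 °C and, as a π-ligand, should rather stabilise the alkylcopper intermediate against β-hydride loss; and the furan C5–H is not metalated by alkylmagnesium halides. Slow addition of 9 at −20 °C should hold homocoupling down, the acidic product is separated from neutral by-products by base extraction, and the quench is kept cold and brief to spare the furan.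

Compound list
1 | furan | c1ccoc1 | starting material
2 | 1,9-dibromononane | BrCCCCCCCCCBr | starting material
3 | 2-furyllithium | [Li]c1ccco1 | intermediate (not isolated)
4 | 2-(9-bromononyl)furan | BrCCCCCCCCCc1ccco1 | intermediate
5 | 8-bromooct-1-yne | C#CCCCCCCBr | starting material
6 | 1,8-dibromooct-1-yne | BrC#CCCCCCCBr | intermediate
7 | hex-5-ynoic acid | OC(=O)CCCC#C | starting material
8 | 14-bromotetradeca-5,7-diynoic acid | OC(=O)CCCC#CC#CCCCCCCBr | intermediate
9 | 9-(furan-2-yl)nonylmagnesium bromide | Br[Mg]CCCCCCCCCc1ccco1 | intermediate (not isolated)
10 | chloromagnesium 14-bromotetradeca-5,7-diynoate | Cl[Mg]OC(=O)CCCC#CC#CCCCCCCBr | intermediate (not isolated)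
11 | 23-(furan-2-yl)tricosa-5,7-diynoic acid | O=C(O)CCCC#CC#CCCCCCCCCCCCCCCCc1ccco1 | target

Total step count: 4
Longest linear sequence: 3 steps (5 → 6 → 8 → 11); the route is convergent, with 4 made in one step from 1 and 2.

Steps most likely to fail

Step 4. What may go wrong: carbometalation of the conjugated diyne by the organocopper or Grignard species, or precipitation of the magnesium carboxylate so that the C14 bromide is not reached and the Grignard reagent is lost to homocoupling. The fallback sets out from 4 (as its Grignard reagent 9) and comes back at 11; it forms the C14–C15 bond before the diyne and the acid are present. 8-Bromooct-1-yne 5 is silylated (LiHMDS, TMSCl, THF, −78 °C) to (8-bromooct-1-yn-1-yl)trimethylsilane F1. Reagent 9 is coupled with F1 (Li2CuCl4 cat., THF, −20 → 0 °C) to 2-[17-(trimethylsilyl)heptadec-16-yn-1-yl]furan F2. K2CO3 in MeOH should remove the silyl group to give 2-(heptadec-16-yn-1-yl)furan F3. Hex-5-ynoic acid 7 is brominated (NBS, AgNO3 cat., acetone) to 6-bromohex-5-ynoic acid F4, and Cadiot–Chodkiewicz coupling of F3 with F4 (CuCl, NH2OH·HCl, n-BuNH2, 0 °C) should give 11.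

Step 3. What may go wrong: displacement of the primary C14 bromide by the amine base during the coupling, and homocoupling of the bromoalkyne. The fallback sets out from 7 and comes back at 11; it carries C14 as an inert chloride through the amine step and activates it afterwards. Commercial 8-chlorooct-1-yne is brominated (NBS, AgNO3 cat.) to 1-bromo-8-chlorooct-1-yne F5, which is coupled with 7 under the Cadiot–Chodkiewicz conditions to 14-chlorotetradeca-5,7-diynoic acid F6. Finkelstein exchange (NaI, acetone, reflux) should give 14-iodotetradeca-5,7-diynoic acid F7. In step 4, F7 takes the place of 8: MeMgCl converts it into chloromagnesium 14-iodotetradeca-5,7-diynoate F8, and copper-catalysed coupling with 9 should give 11.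

Step 1. What may go wrong: substitution at both ends of the symmetrical dibromide, and a difficult separation of 4 from the excess of 2. The fallback sets out from 1 (by way of 3) and comes back at 4; it uses an electrophile with only one leaving group. Commercial 9-bromononan-1-ol is silylated (TBSCl, imidazole, DMF) to (9-bromononyloxy)(tert-butyl)dimethylsilane F9. 2-Furyllithium 3 is alkylated with F9 to tert-butyl{[9-(furan-2-yl)nonyl]oxy}dimethylsilane F10. TBAF in THF should give 9-(furan-2-yl)nonan-1-ol F11, and Appel bromination (CBr4, PPh3, CH2Cl2, 0 °C) should give 4.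

Further compounds
F1 | step 4 | (8-bromooct-1-yn-1-yl)trimethylsilane | C[Si](C)(C)C#CCCCCCCBr
F2 | step 4 | 2-[17-(trimethylsilyl)heptadec-16-yn-1-yl]furan | C[Si](C)(C)C#CCCCCCCCCCCCCCCCc1ccco1
F3 | step 4 | 2-(heptadec-16-yn-1-yl)furan | C#CCCCCCCCCCCCCCCCc1ccco1
F4 | step 4 | 6-bromohex-5-ynoic acid | OC(=O)CCCC#CBr
F5 | step 3 | 1-bromo-8-chlorooct-1-yne | ClCCCCCCC#CBr
F6 | step 3 | 14-chlorotetradeca-5,7-diynoic acid | OC(=O)CCCC#CC#CCCCCCCCl
F7 | step 3 | 14-iodotetradeca-5,7-diynoic acid | OC(=O)CCCC#CC#CCCCCCCI
F8 | step 3 | chloromagnesium 14-iodotetradeca-5,7-diynoate | Cl[Mg]OC(=O)CCCC#CC#CCCCCCCI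
F9 | step 1 | (9-bromononyloxy)(tert-butyl)dimethylsilane | CC(C)(C)[Si](C)(C)OCCCCCCCCCBr
F10 | step 1 | tert-butyl{[9-(furan-2-yl)nonyl]oxy}dimethylsilane | CC(C)(C)[Si](C)(C)OCCCCCCCCCc1ccco1
F11 | step 1 | 9-(furan-2-yl)nonan-1-ol | OCCCCCCCCCc1ccco1
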